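The pitfall with a flat curve is to take it for a reaction that has finished its work, or for a balance that could be shifted. Before you believe either, open a ledger for the coupling partner, which is charged short of the substrate, and see where each mole goes.

common to all: substrate 0.46 M

| charge | coupling partner | remark | time |
|---|---|---|---|
| ash | 0.414 M | the very flask that is asked about, followed so far |  |
| oak | 0.83 M | run made earlier |  |
| flask | 0.414 M |  | 5.0 d |

| ash: time / h | ash: target / % | oak: time / h | oak: target / % |
|---|---|---|---|
| 30.0 | 29.1 | 1.50 | 0.2 |
| 60.0 | 29.4 | 3.00 | 4.6 |
| 96.0 | 29.7 | 5.00 | 26.1 |
| 120 | 29.5 | 6.00 | 43.1 |

(each reading ± 0.5 percentage points)

- east: at 5.0 d take out 90% of the by-product then present, then wait 10 d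
- south-east: change nothing and wait 10 d more
- west: at 5.0 d add coupling partner, 100% of the amount charged, then wait 10 d
- north-east: at 5.0 d add substrate, 50.0% of the amount charged, then wait 10 d

1. target, in percent of the substrate first charged, at 5.0 d
2. the option that brings most further target ("none" if no option brings more than 2 percentage points) (east / south-east / west / north-east / none)
3. target present, in percent of the substrate first charged, after east
4. target present, in percent of the substrate first charged, after south-east

- what is added takes up no volume worth counting
- the analysis behind the earlier runs scatters by 0.5 percentage points, standard deviation

Ash is the flask you are asked about, and its readings average 29.4%. The reading at 120 h stands 0.4 percentage points above the one at 30.0 h, against a scatter of 0.5 points. Oak, with the same substrate and 0.83 M of partner, gains 17 points from 5.00 h to 6.00 h, and its last reading of 43.1% already stands above the level of ash.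

Now the books for ash. The charge is 0.414 M of coupling partner. The first entry, counting one partner per target as my assumption, is 0.135 M of target. Call the partner share the target formed per coupling partner charged, here 32.7%. That leaves an open entry of 0.279 M, while 0.325 M of substrate stands unused.

My reckoning is that the open entry went down a path that gives no target, which makes the partner the limiting reagent. Waiting, more substrate and removing by-product then bring nothing. A fresh 0.414 M of partner, at the same share, brings 29 points.

The forecast gives 29.4% now, 29.5% after east and 29.5% after south-east, and it names west, on this ground: “More partner clearly lifts the ceiling.”

The simulation runs this scheme:

    substrate + coupling partner + by-product → target + 2 by-product (k = 4.10 /M²/h)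
    substrate + coupling partner → target + by-product (k = 0.00140 /M/h)
    coupling partner → decomposed reagent (k = 0.0830 /h)

The flask gives 29.4%, with 29.4% after east and 29.4% after south-east, and west brings 61 points, more than the 29 points reckoned at the old share. At 120 h the flask holds 0% of its coupling partner free and 0.279 M of decomposed reagent, which is the name of the open entry of 0.279 M. Now take a neighbour charged with 1.8 M of substrate and the same partner. A share of 32.7% would put 7.52% of its substrate into target, yet it holds 18.6%, a partner share of 80.9%, beside 0.0798 M of decomposed reagent.

The earlier runs and the new flask were generated by integration for substances that don't exist, noise included.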